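The six-membered ring (C5–C10: C10 quaternary with methyl and vinyl, C8 acyloxy, C6 hydroxy) is cut at C5–C6 and C7–C8. Both bonds lie in homoallylic alcohols that carry an exo-methylene: O–C8–C7–C(=CH2)CO2H is the retron of a 2-alkoxycarbonylallylboration, and HO–C6–C5–C(=CH2) that of a carbonyl-ene reaction. In one flask, an acyclic β-quaternary aldehyde bearing an isobutenyl group is joined to a γ-formyl allylboronate: acid-catalysed allylboration forms C7–C8, lactonisation follows, and the now non-conjugated C6 aldehyde closes the ring by an ene reaction (C5–C6), setting C5 to C8. Allylic oxidation, lactone opening, O8 acylation and deprotection complete the route.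

Key step: step 13

Remark: atoms are numbered as in elemanes (ring C5–C10; C10 bears methyl C14 and vinyl C1=C2; C5 bears C4(=C3)C15; C7 bears C11(=C13)C12). The target is a cis γ-hydroxy acid, so it is assumed to survive only near neutral pH and is never exposed to acid once O6 is free.
Remark: the sense of induction of (S)-TRIP (attack on the Si face of aldehyde 12) is assumed from its behaviour in allyl- and crotylborations of aliphatic aldehydes.

Step 1
Reactants: 1 2-[(4R)-2,2-dimethyl-1,3-dioxolan-4-yl]ethanol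
Product: 2 2-[(4R)-2,2-dimethyl-1,3-dioxolan-4-yl]acetaldehyde
Conditions: Dess–Martin periodinane, CH2Cl2, 0 °C to rt
Reagents that add atoms: none
Why: Dess–Martin oxidation of the primary alcohol is mild enough for the acetonide and leaves the stereocentre untouched.

Step 2
Reactants: 2 2-[(4R)-2,2-dimethyl-1,3-dioxolan-4-yl]acetaldehyde
Product: 3 2-[(4R)-2,2-dimethyl-1,3-dioxolan-4-yl]prop-2-enal
Conditions: Eschenmoser's salt, Et3N, CH2Cl2, rt
Reagents that add atoms: dimethylmethylideneammonium iodide (Eschenmoser's salt), C=[N+](C)C.[I-]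
Why: Mannich reaction of the aldehyde followed by amine elimination (α-methylenation of an aldehyde) installs the methylidene group without creating or touching a stereocentre.

Step 3
Reactants: 3 2-[(4R)-2,2-dimethyl-1,3-dioxolan-4-yl]prop-2-enal
Product: 4 2-[(4R)-2,2-dimethyl-1,3-dioxolan-4-yl]prop-2-enoic acid
Conditions: NaClO2, NaH2PO4, 2-methylbut-2-ene, t-BuOH/H2O, 0 °C to rt
Reagents that add atoms: sodium chlorite, [Na+].[O-]Cl=O
Why: Pinnick oxidation converts the enal into the acrylic acid without affecting the alkene or the acetonide.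

Step 4
Reactants: 5 (but-3-yn-1-yloxy)(tert-butyl)dimethylsilane
Product: 7 (E)-5-[(tert-butyldimethylsilyl)oxy]-3-methylpent-2-en-1-ol, via alkenylalane 6 (not isolated)
Conditions: Me3Al, Cp2ZrCl2 (0.2 equiv), CH2Cl2, 0 °C to rt; then paraformaldehyde, THF, 0 °C to rt
Reagents that add atoms: trimethylaluminium, C[Al](C)C; formaldehyde (as paraformaldehyde), C=O
Why: Negishi zirconium-catalysed carboalumination adds methyl and aluminium syn across the terminal alkyne, and the alkenylalane is trapped by formaldehyde with retention, which fixes the E alkene.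

Step 5
Reactants: 7 (E)-5-[(tert-butyldimethylsilyl)oxy]-3-methylpent-2-en-1-ol
Product: 8 diethyl (E)-5-[(tert-butyldimethylsilyl)oxy]-3-methylpent-2-en-1-yl phosphate
Conditions: ClP(O)(OEt)2, Et3N, DMAP (cat.), CH2Cl2, 0 °C
Reagents that add atoms: diethyl chlorophosphate, CCOP(=O)(Cl)OCC
Why: Phosphorylation of the primary allylic alcohol provides the leaving group for the allylic substitution.

Step 6
Reactants: 8 diethyl (E)-5-[(tert-butyldimethylsilyl)oxy]-3-methylpent-2-en-1-yl phosphate; 9 4,4,5,5-tetramethyl-2-(2-methylprop-1-en-1-yl)-1,3,2-dioxaborolane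
Product: 10 tert-butyl{[(3S)-3-ethenyl-3,5-dimethylhex-4-en-1-yl]oxy}dimethylsilane
Conditions: CuCl (5 mol%), chiral sulfonate-bearing imidazolinium salt (NHC precursor, 5.5 mol%), NaOMe (1.5 equiv), THF, 22 °C
Reagents that add atoms: none
Why: Copper–NHC-catalysed enantioselective allylic substitution (SN2′) with an alkenylboronate delivers the isobutenyl group to the methyl-bearing alkene carbon, which creates the quaternary centre C10 (the ligand enantiomer is chosen for S) and leaves the terminal vinyl group.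

Step 7
Reactants: 10 tert-butyl{[(3S)-3-ethenyl-3,5-dimethylhex-4-en-1-yl]oxy}dimethylsilane
Product: 11 (3S)-3-ethenyl-3,5-dimethylhex-4-en-1-ol
Conditions: TBAF, THF, 0 °C to rt
Reagents that add atoms: none
Why: Fluoride cleavage of the silyl ether frees the primary alcohol without affecting the alkenes or the quaternary centre.

Step 8
Reactants: 11 (3S)-3-ethenyl-3,5-dimethylhex-4-en-1-ol
Product: 12 (3S)-3-ethenyl-3,5-dimethylhex-4-enal
Conditions: Dess–Martin periodinane, CH2Cl2, 0 °C to rt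
Reagents that add atoms: none
Why: Dess–Martin oxidation gives the β-quaternary aldehyde, whose stereocentre cannot be lost by enolisation.

Step 9
Reactants: 13 methyl acrylate; 14 2,2-dimethoxyacetaldehyde
Product: 15 methyl 3-hydroxy-4,4-dimethoxy-2-methylidenebutanoate (racemic)
Conditions: DABCO (0.5 equiv), dioxane/H2O, rt
Reagents that add atoms: none
Why: Morita–Baylis–Hillman reaction of the acrylate with the activated aldehyde builds the C6–C7–C11(–C12)–C13 unit; the racemic carbinol centre is erased in step 11.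

Step 10
Reactants: 15 methyl 3-hydroxy-4,4-dimethoxy-2-methylidenebutanoate (racemic)
Product: 16 methyl 3-acetoxy-4,4-dimethoxy-2-methylidenebutanoate (racemic)
Conditions: Ac2O, pyridine, DMAP (cat.), CH2Cl2, 0 °C to rt
Reagents that add atoms: acetic anhydride, CC(=O)OC(C)=O
Why: DMAP-catalysed acetylation turns the allylic alcohol into a leaving group.

Step 11
Reactants: 16 methyl 3-acetoxy-4,4-dimethoxy-2-methylidenebutanoate (racemic)
Product: 17 methyl (E)-4,4-dimethoxy-2-[(4,4,5,5-tetramethyl-1,3,2-dioxaborolan-2-yl)methyl]but-2-enoate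
Conditions: B2pin2, Pd2(dba)3 (3 mol%), toluene, 50 °C
Reagents that add atoms: bis(pinacolato)diboron, CC1(C)OB(OC1(C)C)B1OC(C)(C)C(C)(C)O1
Why: Palladium-catalysed borylation of the Baylis–Hillman acetate through a π-allyl intermediate places boron on the terminal carbon and should give the thermodynamically preferred E alkene, in which the acetal carbon is cis to CH2B.

Step 12
Reactants: 17 methyl (E)-4,4-dimethoxy-2-[(4,4,5,5-tetramethyl-1,3,2-dioxaborolan-2-yl)methyl]but-2-enoate
Product: 18 methyl (E)-4-oxo-2-[(4,4,5,5-tetramethyl-1,3,2-dioxaborolan-2-yl)methyl]but-2-enoate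
Conditions: Amberlyst-15, acetone/H2O, rt; used at once
Reagents that add atoms: water, O
Why: Acid-catalysed acetal hydrolysis frees the formyl group, the pinacol allylboronate should tolerate the mild acid, and the E geometry (formyl trans to ester) is retained.

Step 13
Reactants: 12 (3S)-3-ethenyl-3,5-dimethylhex-4-enal; 18 methyl (E)-4-oxo-2-[(4,4,5,5-tetramethyl-1,3,2-dioxaborolan-2-yl)methyl]but-2-enoate
Product: 21 (5R,6S,7S,8R,10S)-6-hydroxyelema-1,3,11(13)-trien-12,8-olide, via boryl ether 19 (not isolated), via lactone aldehyde 20 (not isolated)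
Conditions: (S)-TRIP (10 mol%), 4 Å MS, toluene, −20 °C to rt, 18 added slowly; then Sc(OTf)3 (10 mol%), −40 to 0 °C, same flask without work-up
Reagents that add atoms: none
Why: The phosphoric acid activates boronate and aldehyde in a chair Zimmerman–Traxler transition state, so that C7 of 18 adds to C8 of 12 with allyl transposition (forming the C11=C13 methylene); boryl ether 19 lactonises onto the methyl ester, and Sc(OTf)3 then activates the deconjugated C6 aldehyde of 20 for an intramolecular carbonyl-ene reaction with the isobutenyl group, a methyl hydrogen moving to oxygen as C3=C4 forms. The closest known reaction types are the chiral-phosphoric-acid-catalysed crotylboration of aldehydes with pinacol boronates, the lactone-forming additions of 2-alkoxycarbonyl allylboronates, and the Sc(OTf)3-catalysed cyclisation of citronellal to isopulegol. The γ-lactone closes by 5-exo-trig acyl substitution and the cyclohexane by a chair-like type 1 ene closure (6-exo at the carbonyl carbon). C8 is set by the catalyst, C7 by the reagent geometry (C6 cis to CH2B gives the syn adduct and hence the cis lactone), and C6 and C5 by the chair in which O8, O6 and the propenyl group are equatorial and C11 axial, placing 6-OH cis to O8 and C11 and trans to the C5 substituent; C10 comes unchanged from 12 and ends with vinyl axial. The step needs cross-allylboration rather than self-allylboration of 18, and ene closure onto the isobutenyl rather than the vinyl group. The saturated aldehyde 12 is more electrophilic than the conjugated formyl group of 18, 18 is added slowly, and only the trisubstituted alkene can give a six-membered ring with tertiary cationic character at C4.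

Step 14
Reactants: 21 (5R,6S,7S,8R,10S)-6-hydroxyelema-1,3,11(13)-trien-12,8-olide
Product: 22 (5S,6S,7S,8R,10S)-6,15-dihydroxyelema-1,3,11(13)-trien-12,8-olide
Conditions: SeO2 (0.5 equiv), t-BuOOH (3 equiv), CH2Cl2, 0 °C to rt
Reagents that add atoms: selenium dioxide (oxygen carrier), O=[Se]=O; tert-butyl hydroperoxide (terminal oxidant), CC(C)(C)OO
Why: Sharpless SeO2/t-BuOOH allylic hydroxylation (ene reaction then [2,3]-shift) should oxidise the methyl group of the isopropenyl unit, since the vinyl group has no allylic hydrogen and the lactone methylene is electron-poor.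

Step 15
Reactants: 22 (5S,6S,7S,8R,10S)-6,15-dihydroxyelema-1,3,11(13)-trien-12,8-olide
Product: 23 (5S,6S,7R,8R,10S)-6,15-bis[(tert-butyldimethylsilyl)oxy]elema-1,3,11(13)-trien-12,8-olide
Conditions: TBSOTf (2.5 equiv), 2,6-lutidine, CH2Cl2, −78 to 0 °C
Reagents that add atoms: tert-butyldimethylsilyl triflate, CC(C)(C)[Si](C)(C)OS(=O)(=O)C(F)(F)F
Why: Silylation with the silyl triflate protects both the primary allylic and the hindered C6 alcohol while O8 and C12 remain masked in the lactone.

Step 16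
Reactants: 23 (5S,6S,7R,8R,10S)-6,15-bis[(tert-butyldimethylsilyl)oxy]elema-1,3,11(13)-trien-12,8-olide
Product: 25 triisopropylsilyl (5S,6S,7R,8R,10S)-6,15-bis[(tert-butyldimethylsilyl)oxy]-8-hydroxyelema-1,3,11(13)-trien-12-oate, via lithium carboxylate 24 (not isolated)
Conditions: LiOH·H2O (1.1 equiv), THF/H2O, 0 °C; concentrate and dry; then i-Pr3SiCl, DMF, 0 °C
Reagents that add atoms: lithium hydroxide, [Li+].[OH-]; triisopropylsilyl chloride, CC(C)[Si](Cl)(C(C)C)C(C)C
Why: Saponification opens the lactone to the carboxylate, which is silylated on oxygen by the bulky silyl chloride without acidification, so the free C8 alcohol should neither relactonise nor be silylated.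

Step 17
Reactants: 25 triisopropylsilyl (5S,6S,7R,8R,10S)-6,15-bis[(tert-butyldimethylsilyl)oxy]-8-hydroxyelema-1,3,11(13)-trien-12-oate; 4 2-[(4R)-2,2-dimethyl-1,3-dioxolan-4-yl]prop-2-enoic acid
Product: 27 triisopropylsilyl (5S,6S,7R,8R,10S)-6,15-bis[(tert-butyldimethylsilyl)oxy]-8-({2-[(4R)-2,2-dimethyl-1,3-dioxolan-4-yl]prop-2-enoyl}oxy)elema-1,3,11(13)-trien-12-oate, via mixed anhydride 26 (not isolated)
Conditions: 4, 2,4,6-trichlorobenzoyl chloride, Et3N, toluene, rt; then 25, DMAP, toluene, rt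
Reagents that add atoms: none
Why: Yamaguchi esterification through the mixed anhydride acylates the hindered equatorial C8 alcohol with retention at C8, and acid 4 has no α-hydrogen to epimerise.

Step 18
Reactants: 27 triisopropylsilyl (5S,6S,7R,8R,10S)-6,15-bis[(tert-butyldimethylsilyl)oxy]-8-({2-[(4R)-2,2-dimethyl-1,3-dioxolan-4-yl]prop-2-enoyl}oxy)elema-1,3,11(13)-trien-12-oate
Product: 28 (5S,6S,7R,8R,10S)-6-[(tert-butyldimethylsilyl)oxy]-8-{[(3R)-3,4-dihydroxy-2-methylidenebutanoyl]oxy}-15-hydroxyelema-1,3,11(13)-trien-12-oic acid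
Conditions: AcOH/THF/H2O (3:1:1), 40 °C
Reagents that add atoms: none
Why: Mild aqueous acid hydrolysis removes the acetonide, the silyl ester and the primary silyl ether while the hindered secondary C6 silyl ether should stay, so the liberated acid has no free γ-hydroxyl to lactonise with.

Step 19
Reactants: 28 (5S,6S,7R,8R,10S)-6-[(tert-butyldimethylsilyl)oxy]-8-{[(3R)-3,4-dihydroxy-2-methylidenebutanoyl]oxy}-15-hydroxyelema-1,3,11(13)-trien-12-oic acid
Product: 29 (5S,6S,7S,8R,10S)-8-{[(3R)-3,4-dihydroxy-2-methylidenebutanoyl]oxy}-6,15-dihydroxyelema-1,3,11(13)-trien-12-oic acid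
Conditions: HF·pyridine, excess pyridine, THF, 0 °C to rt; cold pH 6–7 phosphate buffer work-up
Reagents that add atoms: none
Why: Pyridine-buffered fluoride desilylation frees the C6 hydroxyl under nearly neutral conditions, under which the γ-hydroxy acid should not close to the lactone and the dihydroxy ester should not migrate.

Compound list
1 | 2-[(4R)-2,2-dimethyl-1,3-dioxolan-4-yl]ethanol | OCC[C@@H]1COC(C)(C)O1 | starting material
2 | 2-[(4R)-2,2-dimethyl-1,3-dioxolan-4-yl]acetaldehyde | O=CC[C@@H]1COC(C)(C)O1 | intermediate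
3 | 2-[(4R)-2,2-dimethyl-1,3-dioxolan-4-yl]prop-2-enal | O=CC(=C)[C@@H]1COC(C)(C)O1 | intermediate
4 | 2-[(4R)-2,2-dimethyl-1,3-dioxolan-4-yl]prop-2-enoic acid | OC(=O)C(=C)[C@@H]1COC(C)(C)O1 | intermediate
5 | (but-3-yn-1-yloxy)(tert-butyl)dimethylsilane | C#CCCO[Si](C)(C)C(C)(C)C | starting material
6 | [(E)-4-(tert-butyldimethylsilyloxy)-2-methylbut-1-en-1-yl]dimethylalane | C[Al](C)/C=C(\C)CCO[Si](C)(C)C(C)(C)C | intermediate
7 | (E)-5-[(tert-butyldimethylsilyl)oxy]-3-methylpent-2-en-1-ol | OC/C=C(\C)CCO[Si](C)(C)C(C)(C)C | intermediate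
8 | diethyl (E)-5-[(tert-butyldimethylsilyl)oxy]-3-methylpent-2-en-1-yl phosphate | CCOP(=O)(OCC)OC/C=C(\C)CCO[Si](C)(C)C(C)(C)C | intermediate
9 | 4,4,5,5-tetramethyl-2-(2-methylprop-1-en-1-yl)-1,3,2-dioxaborolane | CC(C)=CB1OC(C)(C)C(C)(C)O1 | starting material
10 | tert-butyl{[(3S)-3-ethenyl-3,5-dimethylhex-4-en-1-yl]oxy}dimethylsilane | C=C[C@](C)(CCO[Si](C)(C)C(C)(C)C)C=C(C)C | intermediate
11 | (3S)-3-ethenyl-3,5-dimethylhex-4-en-1-ol | C=C[C@](C)(CCO)C=C(C)C | intermediate
12 | (3S)-3-ethenyl-3,5-dimethylhex-4-enal | C=C[C@](C)(CC=O)C=C(C)C | intermediate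
13 | methyl acrylate | C=CC(=O)OC | starting material
14 | 2,2-dimethoxyacetaldehyde | COC(OC)C=O | starting material
15 | methyl 3-hydroxy-4,4-dimethoxy-2-methylidenebutanoate (racemic) | COC(=O)C(=C)C(O)C(OC)OC | intermediate
16 | methyl 3-acetoxy-4,4-dimethoxy-2-methylidenebutanoate (racemic) | COC(=O)C(=C)C(OC(C)=O)C(OC)OC | intermediate
17 | methyl (E)-4,4-dimethoxy-2-[(4,4,5,5-tetramethyl-1,3,2-dioxaborolan-2-yl)methyl]but-2-enoate | COC(OC)/C=C(\CB1OC(C)(C)C(C)(C)O1)C(=O)OC | intermediate
18 | methyl (E)-4-oxo-2-[(4,4,5,5-tetramethyl-1,3,2-dioxaborolan-2-yl)methyl]but-2-enoate | O=C/C=C(\CB1OC(C)(C)C(C)(C)O1)C(=O)OC | intermediate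
19 | methyl (3R,4R,6S)-6-ethenyl-3-formyl-6,8-dimethyl-2-methylidene-4-[(4,4,5,5-tetramethyl-1,3,2-dioxaborolan-2-yl)oxy]non-7-enoate (syn adduct, boryl ether) | C=C[C@](C)(C[C@@H](OB1OC(C)(C)C(C)(C)O1)[C@H](C=O)C(=C)C(=O)OC)C=C(C)C | intermediate
20 | (2R,3R)-2-[(2S)-2-ethenyl-2,4-dimethylpent-3-en-1-yl]-4-methylidene-5-oxooxolane-3-carbaldehyde (cis lactone aldehyde) | C=C[C@](C)(C[C@H]1OC(=O)C(=C)[C@H]1C=O)C=C(C)C | intermediate
21 | (5R,6S,7S,8R,10S)-6-hydroxyelema-1,3,11(13)-trien-12,8-olide (cis-fused lactone; 6-OH cis to the lactone, trans to the C5 isopropenyl; vinyl cis to isopropenyl) | C=C[C@]1(C)C[C@H]2OC(=O)C(=C)[C@H]2[C@@H](O)[C@@H]1C(=C)C | intermediate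
22 | (5S,6S,7S,8R,10S)-6,15-dihydroxyelema-1,3,11(13)-trien-12,8-olide | C=C[C@]1(C)C[C@H]2OC(=O)C(=C)[C@H]2[C@@H](O)[C@@H]1C(=C)CO | intermediate
23 | (5S,6S,7R,8R,10S)-6,15-bis[(tert-butyldimethylsilyl)oxy]elema-1,3,11(13)-trien-12,8-olide | C=C[C@]1(C)C[C@H]2OC(=O)C(=C)[C@H]2[C@@H](O[Si](C)(C)C(C)(C)C)[C@@H]1C(=C)CO[Si](C)(C)C(C)(C)C | intermediate
24 | lithium (5S,6S,7R,8R,10S)-6,15-bis[(tert-butyldimethylsilyl)oxy]-8-hydroxyelema-1,3,11(13)-trien-12-oate | [Li+].C=C[C@]1(C)C[C@@H](O)[C@@H](C(=C)C([O-])=O)[C@@H](O[Si](C)(C)C(C)(C)C)[C@@H]1C(=C)CO[Si](C)(C)C(C)(C)C | intermediate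
25 | triisopropylsilyl (5S,6S,7R,8R,10S)-6,15-bis[(tert-butyldimethylsilyl)oxy]-8-hydroxyelema-1,3,11(13)-trien-12-oate | C=C[C@]1(C)C[C@@H](O)[C@@H](C(=C)C(=O)O[Si](C(C)C)(C(C)C)C(C)C)[C@@H](O[Si](C)(C)C(C)(C)C)[C@@H]1C(=C)CO[Si](C)(C)C(C)(C)C | intermediate
26 | 2-[(4R)-2,2-dimethyl-1,3-dioxolan-4-yl]prop-2-enoic 2,4,6-trichlorobenzoic anhydride | O=C(OC(=O)c1c(Cl)cc(Cl)cc1Cl)C(=C)[C@@H]1COC(C)(C)O1 | intermediate
27 | triisopropylsilyl (5S,6S,7R,8R,10S)-6,15-bis[(tert-butyldimethylsilyl)oxy]-8-({2-[(4R)-2,2-dimethyl-1,3-dioxolan-4-yl]prop-2-enoyl}oxy)elema-1,3,11(13)-trien-12-oate | C=C[C@]1(C)C[C@@H](OC(=O)C(=C)[C@@H]2COC(C)(C)O2)[C@@H](C(=C)C(=O)O[Si](C(C)C)(C(C)C)C(C)C)[C@@H](O[Si](C)(C)C(C)(C)C)[C@@H]1C(=C)CO[Si](C)(C)C(C)(C)C | intermediate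
28 | (5S,6S,7R,8R,10S)-6-[(tert-butyldimethylsilyl)oxy]-8-{[(3R)-3,4-dihydroxy-2-methylidenebutanoyl]oxy}-15-hydroxyelema-1,3,11(13)-trien-12-oic acid | C=C[C@]1(C)C[C@@H](OC(=O)C(=C)[C@@H](O)CO)[C@@H](C(=C)C(=O)O)[C@@H](O[Si](C)(C)C(C)(C)C)[C@@H]1C(=C)CO | intermediate
29 | (5S,6S,7S,8R,10S)-8-{[(3R)-3,4-dihydroxy-2-methylidenebutanoyl]oxy}-6,15-dihydroxyelema-1,3,11(13)-trien-12-oic acid | C=C[C@]1(C)C[C@@H](OC(=O)C(=C)[C@@H](O)CO)[C@@H](C(=C)C(=O)O)[C@@H](O)[C@@H]1C(=C)CO | target

Total step count: 19. Longest linear sequence: 12 steps (steps 4 to 8, then 13 to 19).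

Steps most likely to fail

Step 13. The boronate carries two acceptor groups and may add slowly, attack its own formyl group, or isomerise by migration of boron to the formyl oxygen; the acid may also control the face of the β-quaternary aldehyde poorly. The fallback separates the two bond formations and keeps the formyl group as its acetal. It sets out from 15 and 12. Bromination of 15 with allylic transposition (NBS, Me2S, CH2Cl2) should give methyl (Z)-2-(bromomethyl)-4,4-dimethoxybut-2-enoate F1. An indium-mediated Barbier allylation of 12 with F1 (In powder, THF/H2O, rt; closed chair transition state, syn adducts from the Z bromide) should give the syn hydroxy ester acetal F2 together with its C7,C8-epimeric syn diastereomer F3, which is removed by chromatography. TsOH·H2O in wet acetone then lactonises F2 and frees the aldehyde to give 20, now isolated, and Sc(OTf)3 (10 mol%, CH2Cl2, −40 to 0 °C) closes 20 to 21, where the route is rejoined.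

Step 17. The γ-hydroxy silyl ester may relactonise or pass its silyl group to the C8 hydroxyl under the basic acylation conditions, and acylation of the hindered alcohol may be slow. The fallback replaces the silyl ester by an allyl ester that cannot migrate and is released by palladium. It sets out from 23 through its lithium carboxylate 24, which is alkylated with allyl bromide in DMF to give the hydroxy allyl ester F4. Acylation of F4 with the acid chloride of 4 (made with 1-chloro-N,N,2-trimethylprop-1-en-1-amine; then pyridine, DMAP) should give the diester F5. Pd(PPh3)4 and morpholine in THF remove the allyl group to give the acid F6, and AcOH/THF/H2O (3:1:1, 40 °C) removes the acetonide and the primary silyl ether to give 28, where the route is rejoined.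

Step 19. Under the weakly acidic fluoride conditions the freed C6 hydroxyl may close onto the C12 acid, or the dihydroxy ester may shuffle its acyl group. The fallback frees O6 oxidatively at neutral pH instead. It sets out from 22: 4-methoxybenzyl trichloroacetimidate with La(OTf)3 (cat.) in toluene should give the 6,15-bis(4-methoxybenzyl) ether lactone F7. LiOH·H2O followed by i-Pr3SiCl (as in step 16) gives the hydroxy silyl ester F8, and Yamaguchi esterification with 4 (as in step 17) gives the ester F9. AcOH/THF/H2O removes the acetonide and the silyl ester to give the bis(4-methoxybenzyl) ether acid F10. DDQ in CH2Cl2 with pH 7 buffer at 0 °C then cleaves both benzyl ethers and delivers 29.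

Further compounds
F1 | step 13 | methyl (Z)-2-(bromomethyl)-4,4-dimethoxybut-2-enoate | COC(OC)/C=C(\CBr)C(=O)OC
F2 | step 13 | methyl (3R,4R,6S)-3-(dimethoxymethyl)-6-ethenyl-4-hydroxy-6,8-dimethyl-2-methylidenenon-7-enoate (syn adduct, C7/C8 as in 19) | C=C[C@](C)(C[C@@H](O)[C@H](C(OC)OC)C(=C)C(=O)OC)C=C(C)C
F3 | step 13 | methyl (3S,4S,6S)-3-(dimethoxymethyl)-6-ethenyl-4-hydroxy-6,8-dimethyl-2-methylidenenon-7-enoate (syn adduct, C7 and C8 inverted) | C=C[C@](C)(C[C@H](O)[C@@H](C(OC)OC)C(=C)C(=O)OC)C=C(C)C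
F4 | step 17 | allyl (5S,6S,7R,8R,10S)-6,15-bis[(tert-butyldimethylsilyl)oxy]-8-hydroxyelema-1,3,11(13)-trien-12-oate | C=C[C@]1(C)C[C@@H](O)[C@@H](C(=C)C(=O)OCC=C)[C@@H](O[Si](C)(C)C(C)(C)C)[C@@H]1C(=C)CO[Si](C)(C)C(C)(C)C
F5 | step 17 | allyl (5S,6S,7R,8R,10S)-6,15-bis[(tert-butyldimethylsilyl)oxy]-8-({2-[(4R)-2,2-dimethyl-1,3-dioxolan-4-yl]prop-2-enoyl}oxy)elema-1,3,11(13)-trien-12-oate | C=C[C@]1(C)C[C@@H](OC(=O)C(=C)[C@@H]2COC(C)(C)O2)[C@@H](C(=C)C(=O)OCC=C)[C@@H](O[Si](C)(C)C(C)(C)C)[C@@H]1C(=C)CO[Si](C)(C)C(C)(C)C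
F6 | step 17 | (5S,6S,7R,8R,10S)-6,15-bis[(tert-butyldimethylsilyl)oxy]-8-({2-[(4R)-2,2-dimethyl-1,3-dioxolan-4-yl]prop-2-enoyl}oxy)elema-1,3,11(13)-trien-12-oic acid | C=C[C@]1(C)C[C@@H](OC(=O)C(=C)[C@@H]2COC(C)(C)O2)[C@@H](C(=C)C(=O)O)[C@@H](O[Si](C)(C)C(C)(C)C)[C@@H]1C(=C)CO[Si](C)(C)C(C)(C)C
F7 | step 19 | 6,15-bis[(4-methoxybenzyl)oxy]elema-1,3,11(13)-trien-12,8-olide (ring configuration as in 22) | C=C[C@]1(C)C[C@H]2OC(=O)C(=C)[C@H]2[C@@H](OCc3ccc(OC)cc3)[C@@H]1C(=C)COCc1ccc(OC)cc1
F8 | step 19 | triisopropylsilyl 8-hydroxy-6,15-bis[(4-methoxybenzyl)oxy]elema-1,3,11(13)-trien-12-oate (ring configuration as in 25) | C=C[C@]1(C)C[C@@H](O)[C@@H](C(=C)C(=O)O[Si](C(C)C)(C(C)C)C(C)C)[C@@H](OCc2ccc(OC)cc2)[C@@H]1C(=C)COCc1ccc(OC)cc1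
F9 | step 19 | triisopropylsilyl 8-({2-[(4R)-2,2-dimethyl-1,3-dioxolan-4-yl]prop-2-enoyl}oxy)-6,15-bis[(4-methoxybenzyl)oxy]elema-1,3,11(13)-trien-12-oate (ring configuration as in 27) | C=C[C@]1(C)C[C@@H](OC(=O)C(=C)[C@@H]2COC(C)(C)O2)[C@@H](C(=C)C(=O)O[Si](C(C)C)(C(C)C)C(C)C)[C@@H](OCc2ccc(OC)cc2)[C@@H]1C(=C)COCc1ccc(OC)cc1
F10 | step 19 | 8-{[(3R)-3,4-dihydroxy-2-methylidenebutanoyl]oxy}-6,15-bis[(4-methoxybenzyl)oxy]elema-1,3,11(13)-trien-12-oic acid (ring configuration as in 29) | C=C[C@]1(C)C[C@@H](OC(=O)C(=C)[C@@H](O)CO)[C@@H](C(=C)C(=O)O)[C@@H](OCc2ccc(OC)cc2)[C@@H]1C(=C)COCc1ccc(OC)cc1
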